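**Plan**
1. Retrosynthesis: the C6 benzoate and the C3 carbinol go back to a 3‑keto‑4β,6β‑diol; the C4–CH3 bond is cut to leave a C4 ketone; ring B is then cut at C5–C6 and C9–C10.
2. Enabling feature: ring B holds the quaternary C10 methyl between C9 and C5–H, with oxygen on C6 and the isopropyl group on C7. This is the imprint of the methyl‑bearing C=C of 2‑methoxy‑5‑methylbenzoquinone (ring A, oxygen already at C1, C3 and C4) joined to a 1‑silyloxy‑2‑isopropylbutadiene (C6–C9).
3. Forward: ring A is bought as the quinone and ring B closes in the Diels–Alder step. The later steps only adjust oxidation levels: C4 is methylated, the C1 oxygen is removed by enone transposition, C6 and C3 are reduced, and C6 is benzoylated.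
4. Stereochemistry: C10 from the chiral titanium catalyst; C5 by equilibration to the trans‑decalin; C4 by equatorial Grignard attack anti to the C10 methyl; C7 by hydrogenation directed by the cycloaddition‑derived 6α‑hydroxyl; C6 by hydride attack on the 6‑ketone anti to the C10 methyl; C3 by hydride delivery from the 4β‑hydroxyl.

Key step: step 5

Numbering: eudesmane positions are used for all decalins (ring A = C1–C5 + C10, ring B = C5–C10; angular methyl on C10, isopropyl on C7, carbinol methyl on C4; "15‑nor" = no C4 methyl); β is the face of the C10 methyl.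
The enantiomer of the BINOL titanium catalyst used in step 5 is the one that opens the quinone face leading to adduct 11 with the absolute configuration of its SMILES.

**Step 1**
Reactants: 1 2‑methoxy‑5‑methylphenol
Product: 2 2‑methoxy‑5‑methyl‑1,4‑benzoquinone
Conditions: Fremy's salt (2.2 equiv), aq. KH2PO4, acetone/H2O, 0 °C → rt
Reagents that add atoms: potassium nitrosodisulfonate (Fremy's salt), [K+].[K+].[O]N(S(=O)(=O)[O-])S(=O)(=O)[O-]
Why: Teuber oxidation, in which the phenoxyl radical is trapped at the only free para position and collapses to the p‑quinone, so the 2‑methoxy‑5‑methyl pattern should follow directly from the phenol.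

**Step 2**
Reactants: 3 isovaleraldehyde
Product: 4 N‑tert‑butyl‑3‑methylbutan‑1‑imine
Conditions: t‑BuNH2 (1.1 equiv), MgSO4, Et2O, 0 °C → rt; distil
Reagents that add atoms: tert‑butylamine, CC(C)(C)N
Why: Imine condensation of an unhindered aldehyde with a primary amine, driven by removal of water; the tert‑butyl group later suppresses self‑addition of the metallated imine.

**Step 3**
Reactants: 4 N‑tert‑butyl‑3‑methylbutan‑1‑imine; 5 acetaldehyde
Product: 9 (E)‑2‑isopropylbut‑2‑enal, via lithiated imine 6 (not isolated), via hydroxy imine 7 (not isolated), via aldol 8 (not isolated)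
Conditions: LDA, THF, −78 → 0 °C; MeCHO, −78 °C; then aq. oxalic acid, rt → reflux
Reagents that add atoms: water, O
Why: Wittig‑type directed aldol condensation, in which the lithiated aldimine should add to acetaldehyde without self‑condensation of either aldehyde, and acidic hydrolysis with dehydration should give the conjugated enal (its E geometry is lost in the next step).

**Step 4**
Reactants: 9 (E)‑2‑isopropylbut‑2‑enal
Product: 10 (E)‑1‑(tert‑butyldimethylsilyloxy)‑2‑isopropylbuta‑1,3‑diene
Conditions: TBSOTf, Et3N, Et2O, 0 °C → rt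
Reagents that add atoms: tert‑butyldimethylsilyl triflate, CC(C)(C)[Si](C)(C)OS(=O)(=O)C(F)(F)F
Why: Vinylogous silyl enol ether formation (O‑silylation of the enal, then γ‑deprotonation of the methyl group by the amine), which from the preferred s‑trans enal should place oxygen anti to the vinyl group, i.e. the 1E diene needed for endo cycloaddition.

**Step 5 (key step)**
Reactants: 2 2‑methoxy‑5‑methyl‑1,4‑benzoquinone; 10 (E)‑1‑(tert‑butyldimethylsilyloxy)‑2‑isopropylbuta‑1,3‑diene
Product: 11 cis‑fused endo adduct 6α‑(tert‑butyldimethylsilyloxy)‑3‑methoxy‑15‑nor‑eudesma‑2,7‑diene‑1,4‑dione (5β‑H; 10β‑methyl)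
Conditions: BINOL–TiCl2 (20 mol %, from TiCl2(OiPr)2 and BINOL of the handedness that delivers 11), toluene, −40 → −20 °C; aq. NaHCO3
Reagents that add atoms: none
Why: The titanium(IV) binaphtholate should bind the quinone through the C4 carbonyl and the adjacent C3 methoxy oxygen, and the diene then adds across the methyl‑bearing C5=C10 bond in a concerted but asynchronous, normal‑electron‑demand [4+2] cycloaddition in which C9–C10 bonding runs ahead of C5–C6. The closest known reaction type is the chiral titanium–BINOL‑catalysed Diels–Alder reaction of silyloxy dienes with methoxy‑substituted benzoquinones, together with the tin‑ and titanium‑chelated additions of dienes to this very quinone. Ring B, the only ring formed, closes as a six‑membered carbocycle in the cycloaddition mode, with C5–C6 and C9–C10 made in the same step. C10 is set by the catalyst, whose binaphthyl wall should leave one face of the chelated quinone open; C5 follows from suprafacial addition (H5 cis to the C10 methyl); C6 follows from the endo transition state combined with the E geometry of the dienol ether (6‑OTBS trans to H5). Site selectivity between the two quinone double bonds is needed and is secured because the methoxy‑bearing one is a deactivated vinylogous ester. Regioselectivity is needed and is secured by matching C10, the β‑carbon of the chelated C4 carbonyl, with C9, the diene terminus of largest HOMO coefficient remote from the silyloxy group.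

**Step 6**
Reactants: 11 cis‑fused endo adduct
Product: 12 trans‑fused enedione 6α‑(tert‑butyldimethylsilyloxy)‑3‑methoxy‑15‑nor‑eudesma‑2,7‑diene‑1,4‑dione (5α‑H)
Conditions: DBU (0.1 equiv), CH2Cl2, 0 °C → rt
Reagents that add atoms: none
Why: Base‑catalysed epimerisation α to the C4 ketone through the extended C4–C5 enolate (the usual cis‑to‑trans equilibration of quinone–diene adducts) is expected to favour the trans‑decalin with 5α‑H; C10 is quaternary so no aromatisation is possible, the equatorial C6–O bond lies near the nodal plane of the enolate so loss of silanolate should be slow, and any remaining cis isomer is recycled.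

**Step 7**
Reactants: 12 trans‑fused enedione
Product: 13 6α‑(tert‑butyldimethylsilyloxy)‑4β‑hydroxy‑3‑methoxyeudesma‑2,7‑dien‑1‑one (5α‑H; 4α‑methyl)
Conditions: MeMgBr, THF, −78 °C; aq. NH4Cl
Reagents that add atoms: methylmagnesium bromide, C[Mg]Br
Why: Grignard 1,2‑addition should occur at the C4 ketone only, because the C1 carbonyl is a much less electrophilic vinylogous ester, and the methyl group should enter equatorially from the α face because the axial C10 methyl blocks the β face, giving 4α‑methyl/4β‑hydroxyl.

**Step 8**
Reactants: 13 silyl ether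
Product: 14 4β,6α‑dihydroxy‑3‑methoxyeudesma‑2,7‑dien‑1‑one
Conditions: TBAF, THF, 0 °C → rt
Reagents that add atoms: none
Why: Fluoride‑mediated cleavage of the secondary silyl ether, which touches no stereocenter and leaves the vinylogous ester and the tertiary alcohol intact.

**Step 9**
Reactants: 14 allylic alcohol
Product: 15 4β,6α‑dihydroxy‑3‑methoxyeudesm‑2‑en‑1‑one (7β‑isopropyl; 7α‑H)
Conditions: [Ir(cod)(PCy3)(py)]PF6 (5 mol %), H2 (1 atm), CH2Cl2, rt
Reagents that add atoms: none
Why: Hydroxyl‑directed hydrogenation with Crabtree's catalyst, in which iridium bound to the allylic 6α‑hydroxyl should deliver hydrogen to the α face of C7=C8 (also the face anti to the C10 methyl), setting 7β‑isopropyl, while the electron‑poor push–pull C2=C3 bond is expected to be left alone.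

**Step 10**
Reactants: 15 diol
Product: 16 4β‑hydroxy‑3‑methoxyeudesm‑2‑ene‑1,6‑dione
Conditions: Dess–Martin periodinane, CH2Cl2, 0 °C → rt
Reagents that add atoms: none
Why: Dess–Martin oxidation of the secondary alcohol under non‑basic conditions, with the tertiary 4‑hydroxyl inert and the two α‑centres C5 and C7 already in their stable arrangement (trans fusion, equatorial isopropyl).

**Step 11**
Reactants: 16 hydroxy dione
Product: 18 4β,6β‑dihydroxyeudesm‑1‑en‑3‑one, via allylic alcohol 17 (not isolated)
Conditions: DIBAL‑H (4 equiv), CH2Cl2, −78 °C; then 1 M HCl, THF, 0 °C → rt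
Reagents that add atoms: water, O
Why: DIBAL should reduce the C6 ketone from the α face (the β face is shielded by the syn‑axial C10 methyl and the 4β‑O–Al group, as in 5α‑6‑keto steroids) to give the axial 6β‑alcohol and reduce the C1 vinylogous ester 1,2, after which acid effects the Stork–Danheiser transposition (enol ether hydrolysis and loss of the C1 hydroxyl) to the Δ1‑3‑ketone.

**Step 12**
Reactants: 18 enone diol
Product: 19 6β‑benzoyloxy‑4β‑hydroxyeudesm‑1‑en‑3‑one
Conditions: BzCl (3 equiv), DMAP (1 equiv), pyridine, 50 °C
Reagents that add atoms: benzoyl chloride, O=C(Cl)c1ccccc1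
Why: DMAP‑catalysed acylation, in which only the secondary 6β‑hydroxyl should react because the tertiary 4β‑hydroxyl is too hindered and tertiary esters are disfavoured.

**Step 13**
Reactants: 19 enone benzoate
Product: 20 6β‑benzoyloxy‑4β‑hydroxyeudesman‑3‑one
Conditions: H2 (1 atm), 10% Pd/C, EtOAc, rt
Reagents that add atoms: none
Why: Heterogeneous hydrogenation of the disubstituted enone C1=C2 bond, which creates no stereocenter and should leave the benzoate and the ketone untouched.

**Step 14**
Reactants: 20 keto benzoate
Product: 21 6β‑benzoyloxyeudesmane‑3α,4β‑diol (target)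
Conditions: Me4NBH(OAc)3 (5 equiv), MeCN/AcOH, −20 °C → rt
Reagents that add atoms: none
Why: Evans–Saksena hydroxyl‑directed reduction, in which the 4β‑hydroxyl exchanges onto boron and hydride is delivered intramolecularly to the β face of C3 to give the 3α‑alcohol (trans‑diaxial diol), with a reagent that reduces neither esters nor ketones lacking a neighbouring hydroxyl.

**Compound list**
1 | 2‑methoxy‑5‑methylphenol | COc1ccc(C)cc1O | starting material
2 | 2‑methoxy‑5‑methyl‑1,4‑benzoquinone | COC1=CC(=O)C(C)=CC1=O | intermediate
3 | isovaleraldehyde (3‑methylbutanal) | CC(C)CC=O | starting material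
4 | N‑tert‑butyl‑3‑methylbutan‑1‑imine | CC(C)C/C=N/C(C)(C)C | intermediate
5 | acetaldehyde | CC=O | starting material
6 | lithiated imine (N‑lithio aza‑enolate of 4) | CC(C)C=CN([Li])C(C)(C)C | intermediate
7 | hydroxy imine N‑tert‑butyl‑3‑hydroxy‑2‑isopropylbutan‑1‑imine (present as lithium alkoxide; racemic diastereomer mixture) | CC(O)C(C(C)C)C=NC(C)(C)C | intermediate
8 | aldol 3‑hydroxy‑2‑isopropylbutanal (racemic diastereomer mixture) | CC(O)C(C(C)C)C=O | intermediate
9 | (E)‑2‑isopropylbut‑2‑enal | C/C=C(/C=O)C(C)C | intermediate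
10 | (E)‑1‑(tert‑butyldimethylsilyloxy)‑2‑isopropylbuta‑1,3‑diene (oxygen anti to the vinyl group) | C=C/C(C(C)C)=C/O[Si](C)(C)C(C)(C)C | intermediate
11 | cis‑fused endo adduct, 6α‑(tert‑butyldimethylsilyloxy)‑3‑methoxy‑15‑nor‑eudesma‑2,7‑diene‑1,4‑dione (5β‑H, 10β‑methyl) | CC(C)C1=CC[C@@]2(C)C(=O)C=C(OC)C(=O)[C@H]2[C@H]1O[Si](C)(C)C(C)(C)C | intermediate
12 | trans‑fused enedione, 6α‑(tert‑butyldimethylsilyloxy)‑3‑methoxy‑15‑nor‑eudesma‑2,7‑diene‑1,4‑dione (5α‑H) | CC(C)C1=CC[C@@]2(C)C(=O)C=C(OC)C(=O)[C@@H]2[C@H]1O[Si](C)(C)C(C)(C)C | intermediate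
13 | 6α‑(tert‑butyldimethylsilyloxy)‑4β‑hydroxy‑3‑methoxyeudesma‑2,7‑dien‑1‑one (5α‑H, 4α‑methyl) | CC(C)C1=CC[C@@]2(C)C(=O)C=C(OC)[C@](C)(O)[C@@H]2[C@H]1O[Si](C)(C)C(C)(C)C | intermediate
14 | 4β,6α‑dihydroxy‑3‑methoxyeudesma‑2,7‑dien‑1‑one | CC(C)C1=CC[C@@]2(C)C(=O)C=C(OC)[C@](C)(O)[C@@H]2[C@H]1O | intermediate
15 | 4β,6α‑dihydroxy‑3‑methoxyeudesm‑2‑en‑1‑one (7β‑isopropyl, 7α‑H) | CC(C)[C@@H]1CC[C@@]2(C)C(=O)C=C(OC)[C@](C)(O)[C@@H]2[C@H]1O | intermediate
16 | 4β‑hydroxy‑3‑methoxyeudesm‑2‑ene‑1,6‑dione | CC(C)[C@@H]1CC[C@@]2(C)C(=O)C=C(OC)[C@](C)(O)[C@@H]2C1=O | intermediate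
17 | allylic alcohol 3‑methoxyeudesm‑2‑ene‑1,4β,6β‑triol (C1 configuration immaterial, drawn without descriptor) | CC(C)[C@@H]1CC[C@@]2(C)C(O)C=C(OC)[C@](C)(O)[C@@H]2[C@@H]1O | intermediate
18 | 4β,6β‑dihydroxyeudesm‑1‑en‑3‑one | CC(C)[C@@H]1CC[C@@]2(C)C=CC(=O)[C@](C)(O)[C@@H]2[C@@H]1O | intermediate
19 | 6β‑benzoyloxy‑4β‑hydroxyeudesm‑1‑en‑3‑one | CC(C)[C@@H]1CC[C@@]2(C)C=CC(=O)[C@](C)(O)[C@@H]2[C@@H]1OC(=O)c1ccccc1 | intermediate
20 | 6β‑benzoyloxy‑4β‑hydroxyeudesman‑3‑one | CC(C)[C@@H]1CC[C@@]2(C)CCC(=O)[C@](C)(O)[C@@H]2[C@@H]1OC(=O)c1ccccc1 | intermediate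
21 | 6β‑benzoyloxyeudesmane‑3α,4β‑diol, i.e. (3R,4R,5S,6R,7S,10S)‑3,4‑dihydroxyeudesman‑6‑yl benzoate (5α‑H, 7β‑isopropyl, 10β‑methyl) | CC(C)[C@@H]1CC[C@@]2(C)CC[C@@H](O)[C@](C)(O)[C@@H]2[C@@H]1OC(=O)c1ccccc1 | target

**Count**
Total steps: 14. Longest linear sequence: 13 steps (isovaleraldehyde 3 through steps 2–14); the quinone branch is one step.

**Steps most likely to fail**

Step 5. The diene may add with the opposite orientation or with poor facial discrimination if titanium binds the quinone through one oxygen only. The silyl dienol ether may also be consumed by silyl transfer to the Lewis acid before it cycloadds. The fallback sets out from 2 and 10 and comes back at 11. The cycloaddition is run under tin(IV) chloride chelation (CH2Cl2, −78 → −20 °C), which is known to enforce the required orientation for this quinone. It should give the racemic cis endo adduct, that is 11 together with its mirror image, the enantiomer of adduct 11 F1. The two are separated by preparative chromatography on a chiral stationary phase, and 11 re‑enters at step 6.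

Step 6. With the C7=C8 bond still in place, the equatorial 6‑silyloxy group in the trans isomer suffers allylic strain against the isopropyl group and a peri interaction with the C4 carbonyl. The equilibrium may therefore stop short of the trans isomer, and long contact with base may expel silanolate from the enolate. The fallback sets out from 11 and comes back at 15; it moves the equilibration to a substrate whose ring B is a saturated chair. Compound 11 is desilylated with buffered HF·pyridine (THF, 0 °C) to the cis‑fused hydroxy enedione F2. Hydrogenation directed by the 6α‑hydroxyl (Crabtree's catalyst, H2, CH2Cl2) should give the cis‑fused ring‑B‑saturated ketol F3 with 7β‑isopropyl. Mild base (Et3N, CH2Cl2) should convert F3 into the trans‑fused ketol F4. Methylmagnesium bromide (2.5 equiv, THF, −78 °C), with the C6 magnesium alkoxide chelating the C4 carbonyl, then adds from the α face and gives 15, which continues at step 10.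

Step 12. The axial 6β‑hydroxyl sits between the syn‑axial C10 methyl and 4β‑hydroxyl and next to the isopropyl group, so acyl transfer may stall. Forcing conditions may acylate the tertiary hydroxyl or dehydrate the ketol. The fallback sets out from 18 and comes back at 19; it uses the syn‑diaxial 4β,6β‑diol as a handle. Trimethyl orthobenzoate with catalytic camphorsulfonic acid (CH2Cl2, rt) should give the cyclic 4β,6β‑methyl orthobenzoate F5. Mild aqueous acid (80% AcOH, rt) opens it to the hydroxy benzoate; any tertiary benzoate formed should move to the secondary oxygen by acyl migration on brief treatment with DBU, giving 19.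

**Further compounds**
F1 | step 5 | enantiomer of adduct 11 (ent‑11) | CC(C)C1=CC[C@]2(C)C(=O)C=C(OC)C(=O)[C@@H]2[C@@H]1O[Si](C)(C)C(C)(C)C
F2 | step 6 | cis‑fused hydroxy enedione, 6α‑hydroxy‑3‑methoxy‑15‑nor‑eudesma‑2,7‑diene‑1,4‑dione (5β‑H) | CC(C)C1=CC[C@@]2(C)C(=O)C=C(OC)C(=O)[C@H]2[C@H]1O
F3 | step 6 | cis‑fused ring‑B‑saturated ketol, 6α‑hydroxy‑3‑methoxy‑15‑nor‑eudesm‑2‑ene‑1,4‑dione (5β‑H, 7β‑isopropyl) | CC(C)[C@@H]1CC[C@@]2(C)C(=O)C=C(OC)C(=O)[C@H]2[C@H]1O
F4 | step 6 | trans‑fused ketol, 6α‑hydroxy‑3‑methoxy‑15‑nor‑eudesm‑2‑ene‑1,4‑dione (5α‑H, 7β‑isopropyl) | CC(C)[C@@H]1CC[C@@]2(C)C(=O)C=C(OC)C(=O)[C@@H]2[C@H]1O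
F5 | step 12 | cyclic 4β,6β‑methyl orthobenzoate of 18 (orthoester carbon either configuration) | CC(C)[C@@H]1CC[C@@]2(C)C=CC(=O)[C@]3(C)OC(OC)(c4ccccc4)O[C@H]1[C@H]23
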